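(The data are simulated from invented constants; the scatter is artificial.)

I decided to split the loss of Sbt into a part that follows Ctl and a part that does not, and to see what each way of reading the runs then says about the zeta run.

| setting | beta | gamma | theta | epsilon | zeta |
|---|---|---|---|---|---|
| Sbt | 0.120 M | 0.0480 M | 0.120 M | 0.120 M | 0.120 M |
| Ctl | 2.40 × 10⁻⁴ M | 2.40 × 10⁻⁴ M | 1.20 × 10⁻⁴ M | 2.40 × 10⁻⁴ M | 6.90 × 10⁻⁵ M |
| Pdt |  |  |  | 0.0360 M |  |
| time |  |  |  |  | 15 min |

| run | time / min | [Sbt] / M |
|---|---|---|
| beta run | 0.85 | 0.1066 |
| beta run | 2.6 | 0.0934 |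
| beta run | 4.9 | 0.0842 |
| beta run | 7.8 | 0.0704 |
| beta run | 11 | 0.0623 |
| beta run | 15 | 0.0530 |
| gamma run | 0.85 | 0.0425 |
| gamma run | 2.6 | 0.0335 |
| gamma run | 4.9 | 0.0305 |
| gamma run | 7.8 | 0.0232 |
| gamma run | 11 | 0.0194 |
| gamma run | 15 | 0.0160 |
| theta run | 0.85 | 0.1099 |
| theta run | 2.6 | 0.1002 |
| theta run | 4.9 | 0.0900 |
| theta run | 7.8 | 0.0804 |
| theta run | 11 | 0.0733 |
| theta run | 15 | 0.0617 |
| epsilon run | 0.85 | 0.1145 |
| epsilon run | 2.6 | 0.1090 |
| epsilon run | 4.9 | 0.0959 |
| epsilon run | 7.8 | 0.0875 |
| epsilon run | 11 | 0.0764 |
| epsilon run | 15 | 0.0670 |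

(readings scatter by 0.001 M)

- order of the initial rate in [Sbt], near the charge of the beta run, the rate being that where two percent of its Sbt are Pdt (one fixed amount of Pdt, the same in the runs compared)
- order of the initial rate in [Ctl], near the charge of the beta run, the rate being that where two percent of its Sbt are Pdt
- Sbt in the zeta run at 15 min, as a share of the Sbt charged

- Overall: Sbt -> Pdt, with Ctl as catalyst.
- Constant volume, constant temperature.
- A reading of a species includes what of it is bound.
- An order is taken over about fifteen percent of the charge, up and down.

My measure was the pseudo-first-order constant: the logarithm of the ratio of two Sbt readings, divided by the time between them, which is the closed integral of a rate proportional to Sbt. The plain way took it from charge to the last reading, giving 0.0545 /min in the beta run and 0.0443 /min in the theta run, which has half the Ctl. That is an order in Ctl of 0.297, and with that power the zeta run keeps 56.9% of its Sbt at 15 min.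

The second way used the epsilon run, which holds Pdt from the start. Counting lost Sbt as Pdt, its constant was 0.0438 /min around 0.0508 M of Pdt and 0.0371 /min around 0.0788 M. I assumed that the part following Ctl falls as one over Pdt. Extrapolating these two readings to very large Pdt left 0.0249 /min, a rough reading that I called the floor, the part of the constant that does not follow Ctl. Taking it from the beta and theta constants gave an order of 0.605, and the zeta run then keeps 55.9%.

The two shares lie 1 percentage point apart, but both lean on the beta and theta runs, so that agreement is thin. The orders part, and the plain way cheats there: the floor is half of the beta constant, so treating it as Ctl's work holds the order down. I committed to 0.605 and 55.9%.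

The forecast gave 0.9 for Sbt, from the gamma and beta runs agreeing at equal Pdt, and 0.55 for Ctl and 59% for the zeta run, on the ground that “Halving Ctl stretches the time scale only about 1.35–1.6 times”. Its Ctl order is lower than mine.

The zeta run kept 56.5% of its Sbt at 15 min, and near the charge of the beta run the initial rate had orders of 1.0 in Sbt and 0.74 in Ctl. A quarter of the charge as Pdt took 12.4 min in the theta run against 5.91 min in the beta run.

    2 Ctl ⇌ Ctl2, settled at all times (8600 /M)
    Ctl + Sbt → Pdt + Ctl (2040 /M/min)
    Sbt → Q (0.02058 /min)
    Ctl + Pdt ⇌ Ctl.Pdt, settled at all times (505.0 /M)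

 In the gamma run, Pdt reached a quarter of the charge at 3.05 min; the floor's loss by then, reckoned on the mean of the charge and the 2.6 min reading, leaves 0.0329 M of Sbt, against readings of 0.0335 M at 2.6 min and 0.0305 M at 4.9 min.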